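**Numbering.** Compounds carry the numbers used in the steps (1–23) throughout. Target = 23.

## Analysis of the target

Target 23 is a 5,7-dimethoxyphthalide whose C3 carries a six-methylene tether ending at C2 of a 1,6-dioxaspiro[4.4]nonane, in which ring A (O1, C2–C5) bears the tether and ring B (C5, O6, C7–C9) a methyl group at C7. There are four stereocentres: phthalide C3 (R) and spiroketal C2 (R), C5 (S) and C7 (R); in this arrangement each alkyl substituent is trans to the oxygen of the other ring. C3 and C2 are six CH2 groups apart, so neither can direct the other, and C7 is cut off from C2 by the spiro carbon. C5 is the delicate centre: a five-membered spiroketal has little anomeric or steric bias and C5 epimerises under acid, so the two C5 epimers are expected to be close in energy. The spiroketal is acid-labile, and the phthalide is a benzylic lactone with an acidic C3–H that opens with hard nucleophiles, so the late steps must be few and mild. The plan rests on one feature: both chain-end carbinols stand gamma to a carbon that can be written as an ester carbonyl. C3 is gamma to the lactone carbon C1 through C3a and C7a; C2 is gamma to C5 through C3 and C4, and C5, although at the ketone level in the target, is reachable from a lactone carbonyl by one carbon nucleophile. At both carbinols the arm leading to that carbonyl ranks second and the plain alkyl arm third, and both are R, so one ester-directed ketone reduction can set both.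

## Retrosynthetic reasoning

**Spiroketal C5–O bonds.** Target 23 is opened at C5–O1 and C5–O6 to dihydroxy ketone 21, handled as its C13 silyl ether 20. These bonds form reversibly under mild acid, so the labile unit is made last and C2 and C7 become ordinary carbinols set earlier. The cost is that C5 cannot be directed: the closure is reversible and not face-selective, so the C5 epimer 22 forms in the same flask beside 23. The forward step must therefore withdraw 23 from the equilibrium and send 22 back through the acid.

**C5–C9 bond.** Ketone 20 is cut between the carbonyl carbon and the CH2 of the methyl-bearing arm, giving bis-lactone 13 and organocerium reagent 19, made through alkyllithium 18 from iodide 17. Cutting on this side, not at C4–C5, makes ring A a gamma-lactone, which is what turns C2 into the gamma-carbinol of an ester. The four-carbon piece brings C7 from the chiral pool: 17 comes from (R)-butane-1,3-diol 14 through tosylate 15 and silyl ether 16. Forward, the nucleophile must add once to the aliphatic lactone of 13 and spare the phthalide.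

**Two carbinol C–H bonds and two lactone C–O bonds (key disconnection).** Bis-lactone 13 is opened at both acyl–oxygen bonds to diol diester 12, and the hydrogens at the two carbinol carbons are removed to give the achiral diketo diester 11. No other cut removes both remote stereocentres at once; they cannot be relayed, but each has its own directing ester. Forward, one chiral hydrogenation catalyst must reduce both ketones in the same sense and both hydroxy esters must close.

**Aryl–carboxyl bond.** The aromatic ester of 11 is removed to aryl bromide 10 and then to the unsubstituted ring position in 9. The ester goes in last because a 2-acylbenzoate would not survive the saponification needed for chain assembly. The site is ortho to the acyl group and para to a methoxy group, where electrophilic bromination is expected. Forward: regioselective bromination, then alkoxycarbonylation.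

**C3–C4 bond of the undecanoate chain.** Diketo ester 9 is cut between the aliphatic ketone and the propanoate CH2 into acid chloride 7 and zinc homoenolate 8, that is acid 5 (from ester 4) and methyl 3-iodopropanoate 6. One bond sets the 1,4-relationship of ketone and ester, with a nucleophile that tolerates the aryl ketone.

**Aryl–acyl bond.** Keto ester 4 is cut at the aryl ketone into Grignard reagent 3, from 1-bromo-3,5-dimethoxybenzene 1, and methyl 8-chloro-8-oxooctanoate 2. A 3,5-dimethoxyphenyl ketone is not available by Friedel–Crafts acylation, which would go ortho or para to the methoxy groups, so the ring enters as the nucleophile.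

## Alternatives that were turned down

**Alternative 1:** Disconnection: the C5–C9 bond and both ketal C–O bonds, with the halves taken as lactones, (R)-gamma-valerolactone A1 for ring B and (R)-5-(hex-5-enyl)butanolide A2 for ring A.
- Forward key step: the lithium enolate of A1 is C-acylated by A2 (crossed Claisen). Aqueous acid then opens the acylated lactone, decarboxylates the beta-keto acid (removing the former carbonyl carbon of A1) and closes both rings to hex-5-enyl spiroketal A3.
- For it: C2 and C7 come from the chiral pool, so there is no catalyst sense to verify and no pressure hydrogenation. No organometallic reagent has to choose between two lactones, because the phthalide is attached later. On these points it is stronger than the chosen route.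
- Against it: C5 is equally uncontrolled, since the same acid equilibrium closes the rings. The acylation needs excess enolate and competes with enolisation of A2. A2 needs several chain-extension steps. The alkene of A3 must still be joined to a phthalide fragment whose C3 is set by a separate asymmetric operation, followed by saturation of the link.
- Comparison: it needs more operations and three independent sources of chirality. The chosen route sets C3 and C2 in one operation from an achiral precursor and builds the carbon skeleton with two couplings.

**Alternative 2:** Disconnection: the C3a–C7a bond of the benzene ring; the arene is made last from diketo-dioxinone A4, which already holds the silyl-protected C3 carbinol and the complete spiroketal.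
- Forward key step: a mild base triggers aldol addition of the dioxinone alpha-carbon (future C7a) to the ketone next to the carbinol (future C3a), and dehydration aromatises to benzodioxinone resorcylate A5.
- For it: the ring substitution pattern is fixed by the chain, so no regioselective halogenation and no carbonylation at a crowded position is needed. Here it is clearly stronger than the chosen route, whose steps 4 and 5 carry that risk.
- Against it: the ring is the one part of the target that can be bought with both oxygens in place, and building it from a polycarbonyl chain costs several acylations. The C3 carbinol of A4 is alpha to a ketone and can epimerise under the base. After A5 there remain phenol methylation, dioxinone opening, a second methylation, desilylation and lactonisation, all with the acid-labile spiroketal and its open C5 question on board.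
- Comparison: the chosen route gives up certainty in arene regiochemistry for a much shorter sequence that forms the spiroketal last.

**Alternative 3:** Disconnection: the O1–C5 bond alone; ring B is present as an oxolane in alcohol A6 and ring A is closed oxidatively.
- Forward key step: the C2 hydroxyl is converted to its hypoiodite with PhI(OAc)2 and I2 under irradiation. The alkoxy radical abstracts the C5 hydrogen through a six-membered transition state, the radical is oxidised to the oxocarbenium ion, and the same oxygen closes ring A to heptyl pivalate A7.
- For it: no ketone and no addition to a lactone are needed, the conditions are near neutral, and C5 forms kinetically. In mildness of ring closure it is at least equal to the chosen route.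
- Against it: the cation is planar between two similar CH2 groups, so C5 is no better controlled. The alkoxy radical can fragment or abstract from the tether. A6 needs C2 and C7 set separately. After A7 the pivalate must be removed, the alcohol oxidised, the aryl unit added with control of C3 and the phthalide closed, all in the presence of the spiroketal.
- Comparison: the chosen route sets C3 and C2 together and leaves the spiroketal to the end.

Key step: step 6

## Route

Remark on the chemistry: the two C5 epimers of the spiroketal, 23 and 22, are assumed to be of similar energy and to interconvert under acid. Step 11 is therefore written as an equilibration from which 23 is withdrawn while 22 is returned to the acid in crude form, not as a selective closure.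
Remark: methyl 8-chloro-8-oxooctanoate 2 is taken as a purchased reagent.

Step 1
Reactants: 1 1-bromo-3,5-dimethoxybenzene; 2 methyl 8-chloro-8-oxooctanoate
Product: 4 methyl 8-(3,5-dimethoxyphenyl)-8-oxooctanoate, via aryl Grignard reagent 3 (not isolated)
Conditions: Mg, THF, reflux then rt; added to 2, Fe(acac)3 (3 mol %), THF, −78 °C
Reagents that add atoms: none
Why: Iron-catalysed acylation of a Grignard reagent by an acid chloride; at −78 °C with Fe(acac)3 (trivalent iron precatalyst) the acid chloride should react far faster than the methyl ester or the ketone being formed, so the aryl ketone is expected without tertiary alcohol.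

Step 2
Reactants: 4 methyl 8-(3,5-dimethoxyphenyl)-8-oxooctanoate
Product: 5 8-(3,5-dimethoxyphenyl)-8-oxooctanoic acid
Conditions: LiOH·H2O, THF–H2O, rt; then 1 M HCl
Reagents that add atoms: lithium hydroxide, [Li+].[OH-]
Why: Saponification of an unhindered methyl ester; the aryl ketone is inert, and the hydrolysis is placed here because the ring carries no ester yet.

Step 3
Reactants: 5 8-(3,5-dimethoxyphenyl)-8-oxooctanoic acid; 6 methyl 3-iodopropanoate
Product: 9 methyl 11-(3,5-dimethoxyphenyl)-4,11-dioxoundecanoate, via acid chloride 7 (not isolated), via zinc homoenolate 8 (not isolated)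
Conditions: 5, (COCl)2, DMF (cat.), CH2Cl2, 0 °C → rt, concentrate; 6, Zn dust (activated with BrCH2CH2Br, TMSCl), THF, 35 °C; then 7 + 8, Pd(PPh3)4 (5 mol %), THF, 0 °C → rt
Reagents that add atoms: none
Why: Negishi-type acylation: zerovalent palladium inserts into the acyl chloride, the zinc homoenolate transmetalates and reductive elimination gives the 4-oxo ester; the organozinc reagent should not add to the aryl ketone or to esters.

Step 4
Reactants: 9 methyl 11-(3,5-dimethoxyphenyl)-4,11-dioxoundecanoate
Product: 10 methyl 11-(2-bromo-3,5-dimethoxyphenyl)-4,11-dioxoundecanoate
Conditions: NBS (1.05 equiv), MeCN, 0 °C → rt, dark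
Reagents that add atoms: N-bromosuccinimide, O=C1CCC(=O)N1Br
Why: Electrophilic aromatic bromination; the position ortho to the acyl group is para to one methoxy group and ortho to the other and is less hindered than the position between the two methoxy groups, so substitution is expected there, and without acid or radical initiation the ketone alpha-positions should stay untouched.

Step 5
Reactants: 10 methyl 11-(2-bromo-3,5-dimethoxyphenyl)-4,11-dioxoundecanoate
Product: 11 methyl 2-(11-methoxy-8,11-dioxoundecanoyl)-4,6-dimethoxybenzoate
Conditions: CO (1–5 atm), Pd(OAc)2 (5 mol %), Xantphos (6 mol %), Et3N, MeOH–DMF, 80 °C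
Reagents that add atoms: carbon monoxide, [C-]#[O+]; methanol, CO
Why: Palladium-catalysed alkoxycarbonylation of an aryl bromide: zerovalent palladium formed from Pd(OAc)2 inserts into C–Br, CO insertion gives the aroylpalladium species and methanol cleaves it to the ester; the wide-bite-angle diphosphine is the ligand type suited to ortho-substituted bromides at low CO pressure, and the ketones and chain ester are spectators.

Step 6
Reactants: 11 methyl 2-(11-methoxy-8,11-dioxoundecanoyl)-4,6-dimethoxybenzoate
Product: 13 (3R)-5,7-dimethoxy-3-{6-[(2R)-5-oxooxolan-2-yl]hexyl}-2-benzofuran-1(3H)-one, via diol diester 12 (not isolated)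
Conditions: H2 (about 100 atm), RuCl2[(R)-BINAP](dmf)n (2 mol %), MeOH, 35–50 °C; then p-TsOH (cat.), toluene, 60 °C
Reagents that add atoms: none
Why: Under H2 the dichloride precatalyst becomes a BINAP–ruthenium monohydride (divalent ruthenium); each ketone of 11 binds it together with the carbonyl oxygen of its own ester in a seven-membered chelate, the hydride migrates to the ketone carbon inside that chelate, and protonolysis by methanol releases the alcohol while H2 restores the hydride. The closest known reaction type is the BINAP–ruthenium hydrogenation of 4-oxo esters to gamma-lactones and of 2-acylbenzoates to phthalides; 11 holds one member of each class, six methylene groups apart, so the two sites cannot compete for one metal centre. Diol diester 12 then lactonises twice, each time by 5-exo-trig acyl substitution of a gamma-hydroxyl on its ester carbonyl: the benzylic hydroxyl closes the phthalide on the aryl ester and the aliphatic hydroxyl closes the butanolide on the chain ester, the acid finish completing whatever has not closed during hydrogenation. Phthalide C3 is controlled by the ligand through the aryl-ester chelate and the butanolide carbinol (the later spiroketal C2) by the same ligand through the chain-ester chelate; there is no substrate control. Because the chelating arm ranks second and the non-chelating alkyl arm third at both carbons, one ligand antipode must give the same descriptor twice, and (R)-BINAP is expected to give R,R by analogy with simple 4-oxo esters; the sense is to be confirmed on mono-ketone models of both classes and the (S)-ligand used if it proves opposite. The step needs chemoselectivity for ketone over ester and arene, which this catalyst type provides, and it needs both ketones to react through the chelate, which is secured by each ketone having exactly one ester at the gamma position. Since the two centres form independently, a shortfall at either site would appear as a remote diastereomer that is hard to remove, so high catalyst control is required at both.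

Step 7
Reactants: 14 (R)-butane-1,3-diol
Product: 15 (3R)-3-hydroxybutyl 4-methylbenzenesulfonate
Conditions: TsCl (1.0 equiv), Et3N, DMAP (cat.), CH2Cl2, −20 → 0 °C
Reagents that add atoms: p-toluenesulfonyl chloride, Cc1ccc(cc1)S(=O)(=O)Cl
Why: Selective sulfonylation of the primary hydroxyl of a 1,3-diol on steric grounds; the stereocentre is not involved.

Step 8
Reactants: 15 (3R)-3-hydroxybutyl 4-methylbenzenesulfonate
Product: 16 (3R)-3-[(tert-butyldimethylsilyl)oxy]butyl 4-methylbenzenesulfonate
Conditions: TBSCl, imidazole, DMF, rt
Reagents that add atoms: tert-butyldimethylsilyl chloride, CC(C)(C)[Si](C)(C)Cl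
Why: Standard silylation of a secondary alcohol; the silyl ether masks the hydroxyl during the organometallic step and should fall off in the final acid step.

Step 9
Reactants: 16 (3R)-3-[(tert-butyldimethylsilyl)oxy]butyl 4-methylbenzenesulfonate
Product: 17 tert-butyl{[(2R)-4-iodobutan-2-yl]oxy}dimethylsilane
Conditions: NaI, acetone, reflux
Reagents that add atoms: sodium iodide, [Na+].[I-]
Why: Finkelstein displacement of a primary tosylate by iodide (SN2 at the primary carbon, remote from the stereocentre).

Step 10
Reactants: 17 tert-butyl{[(2R)-4-iodobutan-2-yl]oxy}dimethylsilane; 13 (3R)-5,7-dimethoxy-3-{6-[(2R)-5-oxooxolan-2-yl]hexyl}-2-benzofuran-1(3H)-one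
Product: 20 (3R)-3-[(7R,13R)-13-(tert-butyldimethylsilyloxy)-7-hydroxy-10-oxotetradecyl]-5,7-dimethoxy-2-benzofuran-1(3H)-one (in equilibrium with its five-membered hemiketal), via alkyllithium 18 (not isolated), via organocerium reagent 19 (not isolated)
Conditions: 17, t-BuLi (2.1 equiv), Et2O–pentane, −78 °C; anhydrous CeCl3, THF, −78 °C; then 13 (19 in slight excess), THF, −78 °C; aq. NH4Cl at −78 °C
Reagents that add atoms: none
Why: Iodine–lithium exchange, transmetalation to the weakly basic organocerium reagent (trivalent cerium) and 1,2-addition to a lactone carbonyl; the tetrahedral adduct should persist at −78 °C so that one addition is expected, and enolisation of the lactone or deprotonation at C3 should be suppressed. The butanolide is an unhindered alkyl ester, whereas the phthalide carbonyl is conjugated to a ring with ortho and para methoxy donors and flanked by the C7 methoxy group, which should leave it untouched by a slight excess of reagent. The methyl-bearing carbinol comes unchanged from 14.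

Step 11
Reactants: 20 (3R)-3-[(7R,13R)-13-(tert-butyldimethylsilyloxy)-7-hydroxy-10-oxotetradecyl]-5,7-dimethoxy-2-benzofuran-1(3H)-one
Product: 23 (3R)-5,7-dimethoxy-3-{6-[(2R,5S,7R)-7-methyl-1,6-dioxaspiro[4.4]nonan-2-yl]hexyl}-2-benzofuran-1(3H)-one, via dihydroxy ketone 21 (not isolated), via C5 epimer 22 (not isolated)
Conditions: CSA (0.2 equiv), MeOH–CH2Cl2, rt; Et3N, concentrate; chromatography, 23 collected; all remaining fractions (crude 22) returned without purification to CSA, CH2Cl2, rt; cycle repeated
Reagents that add atoms: none
Why: Acid-catalysed methanolysis of the silyl ether gives 21, which closes through its hemiketal and the oxocarbenium ion (spiroketalisation); C2 and C7 are fixed carbinol carbons and are not touched. The ion is captured on both faces, so 22 forms beside 23, but 22 re-ionises under the same acid and recloses, and because a five-membered spiroketal has little anomeric or steric bias the two are expected in comparable amounts at equilibrium. Withdrawing 23 by chromatography and sending the crude remainder back to the acid should therefore drain 22 into 23 without 22 ever being purified.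

## Compound list

1 | 1-bromo-3,5-dimethoxybenzene | COc1cc(Br)cc(OC)c1 | starting material
2 | methyl 8-chloro-8-oxooctanoate | COC(=O)CCCCCCC(=O)Cl | starting material
3 | (3,5-dimethoxyphenyl)magnesium bromide | COc1cc(OC)cc([Mg]Br)c1 | intermediate (not isolated)
4 | methyl 8-(3,5-dimethoxyphenyl)-8-oxooctanoate | COC(=O)CCCCCCC(=O)c1cc(OC)cc(OC)c1 | intermediate
5 | 8-(3,5-dimethoxyphenyl)-8-oxooctanoic acid | OC(=O)CCCCCCC(=O)c1cc(OC)cc(OC)c1 | intermediate
6 | methyl 3-iodopropanoate | COC(=O)CCI | starting material
7 | 8-(3,5-dimethoxyphenyl)-8-oxooctanoyl chloride | ClC(=O)CCCCCCC(=O)c1cc(OC)cc(OC)c1 | intermediate (not isolated)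
8 | (3-methoxy-3-oxopropyl)zinc iodide | COC(=O)CC[Zn]I | intermediate (not isolated)
9 | methyl 11-(3,5-dimethoxyphenyl)-4,11-dioxoundecanoate | COC(=O)CCC(=O)CCCCCCC(=O)c1cc(OC)cc(OC)c1 | intermediate
10 | methyl 11-(2-bromo-3,5-dimethoxyphenyl)-4,11-dioxoundecanoate | COC(=O)CCC(=O)CCCCCCC(=O)c1cc(OC)cc(OC)c1Br | intermediate
11 | methyl 2-(11-methoxy-8,11-dioxoundecanoyl)-4,6-dimethoxybenzoate | COc1cc(OC)c(C(=O)OC)c(c1)C(=O)CCCCCCC(=O)CCC(=O)OC | intermediate (key-step precursor)
12 | methyl 2-[(1R,8R)-1,8-dihydroxy-11-methoxy-11-oxoundecyl]-4,6-dimethoxybenzoate | COc1cc(OC)c(C(=O)OC)c(c1)[C@H](O)CCCCCC[C@@H](O)CCC(=O)OC | intermediate (not isolated)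
13 | (3R)-5,7-dimethoxy-3-{6-[(2R)-5-oxooxolan-2-yl]hexyl}-2-benzofuran-1(3H)-one | COc1cc(OC)c2c(c1)[C@@H](CCCCCC[C@@H]1CCC(=O)O1)OC2=O | intermediate (key-step product)
14 | (R)-butane-1,3-diol | C[C@@H](O)CCO | starting material
15 | (3R)-3-hydroxybutyl 4-methylbenzenesulfonate | C[C@@H](O)CCOS(=O)(=O)c1ccc(C)cc1 | intermediate
16 | (3R)-3-[(tert-butyldimethylsilyl)oxy]butyl 4-methylbenzenesulfonate | C[C@@H](O[Si](C)(C)C(C)(C)C)CCOS(=O)(=O)c1ccc(C)cc1 | intermediate
17 | tert-butyl{[(2R)-4-iodobutan-2-yl]oxy}dimethylsilane | C[C@@H](O[Si](C)(C)C(C)(C)C)CCI | intermediate
18 | [(3R)-3-(tert-butyldimethylsilyloxy)butyl]lithium | C[C@@H](O[Si](C)(C)C(C)(C)C)CC[Li] | intermediate (not isolated)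
19 | [(3R)-3-(tert-butyldimethylsilyloxy)butyl]cerium dichloride | C[C@@H](O[Si](C)(C)C(C)(C)C)CC[Ce](Cl)Cl | intermediate (not isolated)
20 | (3R)-3-[(7R,13R)-13-(tert-butyldimethylsilyloxy)-7-hydroxy-10-oxotetradecyl]-5,7-dimethoxy-2-benzofuran-1(3H)-one | COc1cc(OC)c2c(c1)[C@@H](CCCCCC[C@@H](O)CCC(=O)CC[C@@H](C)O[Si](C)(C)C(C)(C)C)OC2=O | intermediate
21 | (3R)-3-[(7R,13R)-7,13-dihydroxy-10-oxotetradecyl]-5,7-dimethoxy-2-benzofuran-1(3H)-one | COc1cc(OC)c2c(c1)[C@@H](CCCCCC[C@@H](O)CCC(=O)CC[C@@H](C)O)OC2=O | intermediate (not isolated)
22 | (3R)-5,7-dimethoxy-3-{6-[(2R,5R,7R)-7-methyl-1,6-dioxaspiro[4.4]nonan-2-yl]hexyl}-2-benzofuran-1(3H)-one | COc1cc(OC)c2c(c1)[C@@H](CCCCCC[C@@H]1CC[C@@]3(CC[C@@H](C)O3)O1)OC2=O | intermediate (not isolated; C5 epimer formed in step 11 and re-equilibrated to 23 in the same operation)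
23 | (3R)-5,7-dimethoxy-3-{6-[(2R,5S,7R)-7-methyl-1,6-dioxaspiro[4.4]nonan-2-yl]hexyl}-2-benzofuran-1(3H)-one | COc1cc(OC)c2c(c1)[C@@H](CCCCCC[C@@H]1CC[C@]3(CC[C@@H](C)O3)O1)OC2=O | target

## Step count and least certain steps

Total: 11 steps. Longest linear sequence: 8 steps (steps 1–6, 10, 11, from 1); the side-chain branch is steps 7–9.

**Step 6 (key step).** The most likely failure is incomplete or poorly selective reduction at the aryl ketone. The aryl ester of 11 is twisted out of the ring plane by its two ortho neighbours and may chelate the metal less well than a simple 2-acylbenzoate, and in acidic methanol the ketones may be diverted into ketals that are reduced slowly. Any leakage at either site gives a remote diastereomer that is hard to separate. Fallback: starting from 11, both esters are saponified (LiOH, THF–H2O) to 2-(10-carboxy-8-oxodecanoyl)-4,6-dimethoxybenzoic acid F1. F1 is treated with diisopinocampheylborane Ipc2BH (THF, 0 °C), so that each carboxylic acid forms an acyloxyborane that reduces its own gamma-ketone intramolecularly, a known reduction class for 4-oxo acids and 2-acylbenzoic acids. The antipode of the borane is chosen from the sense established for those classes. Oxidative work-up and acid lactonisation (p-TsOH, toluene) return the route at 13. Each carboxyl still controls its own ketone, but a stoichiometric chiral borane replaces the catalytic hydrogenation.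

**Step 10.** The most likely failure is loss of chemoselectivity: attack on the phthalide carbonyl, a second addition after collapse of the first adduct, or enolisation of the butanolide that returns 13. Fallback: starting from 13, the nucleophile is changed to a less basic alkynyl anion. Purchased (R)-but-3-yn-2-ol F2 is silylated (TBSCl, imidazole) to tert-butyl{[(2R)-but-3-yn-2-yl]oxy}dimethylsilane F3. Its lithium acetylide (n-BuLi, THF, −78 °C) is added to 13 to give (3R)-3-[(7R,13R)-13-(tert-butyldimethylsilyloxy)-7-hydroxy-10-oxotetradec-11-yn-1-yl]-5,7-dimethoxy-2-benzofuran-1(3H)-one F4, and hydrogenation of the triple bond (H2, Pd/C, EtOAc) returns the route at 20.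

**Step 11.** The most likely failure is lack of facial preference at C5 combined with poor chromatographic resolution of the two spiro epimers: both form and interconvert, so the supply of 23 depends on a clean diastereomer separation and on repeated return of the crude fractions holding 22 to the acid. Fallback: starting from 20, the hemiketal is dehydrated (MsCl, Et3N, CH2Cl2) to the cyclic enol ether (3R)-3-{6-[(2R)-5-{(3R)-3-[tert-butyl(dimethyl)silyloxy]butyl}-2,3-dihydrofuran-2-yl]hexyl}-5,7-dimethoxy-2-benzofuran-1(3H)-one F5; the exocyclic isomer would serve equally. Desilylation (TBAF, THF) gives (3R)-3-{6-[(2R)-5-[(3R)-3-hydroxybutyl]-2,3-dihydrofuran-2-yl]hexyl}-5,7-dimethoxy-2-benzofuran-1(3H)-one F6. F6 is closed with a catalytic confined chiral BINOL-derived imidodiphosphoric acid in a non-polar solvent at low temperature. This is the known catalytic asymmetric spiroacetalisation of hydroxy enol ethers, in which the chiral counter-anion decides the face of the oxocarbenium ion under kinetic conditions. The catalyst antipode is chosen to favour 23, where the route is rejoined.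

**Step 5.** The most likely failure is slow oxidative addition at a di-ortho-substituted, electron-rich aryl bromide, together with capture of the aroylpalladium intermediate by the neighbouring ketone instead of methanol. Fallback: starting from 9, the carboxyl carbon is introduced by electrophilic substitution instead. Rieche formylation (Cl2CHOMe, TiCl4, CH2Cl2, −78 → 0 °C) at the same ring position gives methyl 11-(2-formyl-3,5-dimethoxyphenyl)-4,11-dioxoundecanoate F7. Pinnick oxidation (NaClO2, NaH2PO4, 2-methyl-2-butene, t-BuOH–H2O) gives 2-(11-methoxy-8,11-dioxoundecanoyl)-4,6-dimethoxybenzoic acid F8, and O-methylation of the carboxylate (MeI, K2CO3, DMF) returns the route at 11.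

## Further compounds

F1 | step 6 | 2-(10-carboxy-8-oxodecanoyl)-4,6-dimethoxybenzoic acid | COc1cc(OC)c(C(=O)O)c(c1)C(=O)CCCCCCC(=O)CCC(=O)O
F2 | step 10 | (R)-but-3-yn-2-ol | C[C@@H](O)C#C
F3 | step 10 | tert-butyl{[(2R)-but-3-yn-2-yl]oxy}dimethylsilane | C[C@@H](O[Si](C)(C)C(C)(C)C)C#C
F4 | step 10 | (3R)-3-[(7R,13R)-13-(tert-butyldimethylsilyloxy)-7-hydroxy-10-oxotetradec-11-yn-1-yl]-5,7-dimethoxy-2-benzofuran-1(3H)-one | COc1cc(OC)c2c(c1)[C@@H](CCCCCC[C@@H](O)CCC(=O)C#C[C@@H](C)O[Si](C)(C)C(C)(C)C)OC2=O
F5 | step 11 | (3R)-3-{6-[(2R)-5-{(3R)-3-[tert-butyl(dimethyl)silyloxy]butyl}-2,3-dihydrofuran-2-yl]hexyl}-5,7-dimethoxy-2-benzofuran-1(3H)-one | COc1cc(OC)c2c(c1)[C@@H](CCCCCC[C@@H]1CC=C(CC[C@@H](C)O[Si](C)(C)C(C)(C)C)O1)OC2=O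
F6 | step 11 | (3R)-3-{6-[(2R)-5-[(3R)-3-hydroxybutyl]-2,3-dihydrofuran-2-yl]hexyl}-5,7-dimethoxy-2-benzofuran-1(3H)-one | COc1cc(OC)c2c(c1)[C@@H](CCCCCC[C@@H]1CC=C(CC[C@@H](C)O)O1)OC2=O
F7 | step 5 | methyl 11-(2-formyl-3,5-dimethoxyphenyl)-4,11-dioxoundecanoate | COC(=O)CCC(=O)CCCCCCC(=O)c1cc(OC)cc(OC)c1C=O
F8 | step 5 | 2-(11-methoxy-8,11-dioxoundecanoyl)-4,6-dimethoxybenzoic acid | COC(=O)CCC(=O)CCCCCCC(=O)c1cc(OC)cc(OC)c1C(=O)O
A1 | alternative 1 | (R)-gamma-valerolactone, (5R)-5-methyloxolan-2-one | C[C@@H]1CCC(=O)O1
A2 | alternative 1 | (5R)-5-(hex-5-en-1-yl)oxolan-2-one | C=CCCCC[C@@H]1CCC(=O)O1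
A3 | alternative 1 | (2R,5S,7R)-2-(hex-5-en-1-yl)-7-methyl-1,6-dioxaspiro[4.4]nonane | C=CCCCC[C@@H]1CC[C@]2(CC[C@@H](C)O2)O1
A4 | alternative 2 | 6-{(5R)-5-(tert-butyldimethylsilyloxy)-11-[(2R,5S,7R)-7-methyl-1,6-dioxaspiro[4.4]nonan-2-yl]-2,4-dioxoundecyl}-2,2-dimethyl-4H-1,3-dioxin-4-one | CC1(C)OC(=CC(=O)O1)CC(=O)CC(=O)[C@H](O[Si](C)(C)C(C)(C)C)CCCCCC[C@@H]2CC[C@]3(CC[C@@H](C)O3)O2
A5 | alternative 2 | 5-{(1R)-1-(tert-butyldimethylsilyloxy)-7-[(2R,5S,7R)-7-methyl-1,6-dioxaspiro[4.4]nonan-2-yl]heptyl}-7-hydroxy-2,2-dimethyl-4H-1,3-benzodioxin-4-one | CC1(C)Oc2cc(O)cc([C@H](O[Si](C)(C)C(C)(C)C)CCCCCC[C@@H]3CC[C@]4(CC[C@@H](C)O4)O3)c2C(=O)O1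
A6 | alternative 3 | (8R)-8-hydroxy-10-[(5R)-5-methyloxolan-2-yl]decyl 2,2-dimethylpropanoate (either configuration at oxolane C2, which is destroyed in the key step) | CC(C)(C)C(=O)OCCCCCCC[C@@H](O)CCC1CC[C@@H](C)O1
A7 | alternative 3 | 7-[(2R,5S,7R)-7-methyl-1,6-dioxaspiro[4.4]nonan-2-yl]heptyl 2,2-dimethylpropanoate | CC(C)(C)C(=O)OCCCCCCC[C@@H]1CC[C@]2(CC[C@@H](C)O2)O1
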